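(The data come from a simulation for substances that don't exist; the scatter is artificial.)

**In the vessel.** The stirred vessel holds D in the first phase at 0.050 M and X in the second phase, charged at 0.0500 M, with the second phase at 0.50 of the first by volume; I leave this note for whoever reads it at 4.0 min.

| flask | D | X | remark | time | volume of the second phase over the first |
|---|---|---|---|---|---|
| Monday's | 0.10 M | 0.050 M | run made earlier |  |  |
| flask | 0.050 M | 0.0500 M |  | 4.0 min | 0.50 |

- Monday's (time / s: L / %, D / %): 10.0: 0, 99.2; 15.0: 0.9, 99.3; 25.0: 1.7, 99.1; 30.0: 2.6, 97.1; 40.0: 3.3, 96.8; 50.0: 5.1, 95.2

(scatter of a reading: 0.5 percentage points)

- for L the G are counted in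
- in the second phase: X, G; everything else is in the first
- charges count per volume of the first phase; a concentration in a rate is the amount of a species over the volume of its own phase; every rate counts per litre of the first phase
- the earlier runs hold the two phases in the same ratio of volumes as the flask asked about

* the L and G together standing at 4.0 min, as a percentage of the D charged
* part of the D charged that has reacted at 4.0 min

**Monday's draw.** Of Monday's 0.10 M of D, L reads 5.1% at 50.0 s, and I reckon that lost part rather than the large remainder, which makes the draw, the molarity of D gone per minute averaged from the start, 0.00612 M/min. That reading carries a scatter of 0.5 percentage points. I take it that X has to cross from its own phase, and by the L readings the later half of Monday's run gave twice what the earlier half gave, so I assume the draw follows that crossing and not [D], which is zero order in D, with the X charge the same in this flask.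

**When you come.** By my reckoning this flask has lost 0.0245 M of D at 4.0 min, which is 49.0% of its charge, with L and G close under that. The forecast says 21% (15% to 36%) for L and G and 22% (16% to 37%) for D reacted, and adds “One run cannot fix the orders.” My figure stands above its high end for D reacted. Leave the phase ratio as it is, since Monday's run held the same ratio.

    J ⇌ X, rate k1*([J] - [X]/K1) per volume of the first phase (partition coefficient = 1.60, kL = 0.200 /min)
    D + J → L (k = 24.0 /M/min)
    L ⇌ G, rate k3*([L] - [G]/K3) per volume of the first phase (partition coefficient = 2.50, kL = 0.360 /min)
    L → Z (k = 0.0600 /min)

**The result.** This flask gives 40.3% for L and G and 43.8% for D reacted at 4.0 min, and Z, at 3.54%, stands for the gap between them. Its draw, averaged from the start to 4.0 min, is 0.00547 M/min, somewhat less than the 0.00612 M/min read from Monday's run up to 50.0 s, with a D charge half of Monday's. The neighbouring flask with 0.020 M of D, read at the same 4.0 min, has 61.8% reacted, a draw of 0.00309 M/min, half of the draw read from Monday's run.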